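If Qa is charged at several equivalents but also consumes itself, the equivalents say little until its balance is written.

    Qa + Ly → Ty (k1 = 2900 /M/min)
    Ky + Ty ⇌ Eb (K2 = 37 /M, k2 = 41000 /M/min)
    Eb → Wa + Ul (k3 = 120 /min)
    Ul ⇌ Dx (K4 = 0.64, k4 = 120 /min)
    Dx → Ly + Qo (k5 = 120 /min)
    2 Eb → Yx (k6 = 1100 /M/min)
    2 Qa → Vy (k7 = 8.8 /M/min)

Ky 19 mM; Qa 2.50 equiv; Ly 0.2 mol%

- a species is counted by the Ky in it: one Yx counts as two
- for a step with 2 of a species take k times the square, and two of it per event
- a form made of two catalysts counts as two
- charge of Ky (flask): 19 mM

* the form that holds most of the catalyst when 30% of the Ky are converted (Yx / Dx / Ty / Ly / Ul / Eb)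
* its share of the catalyst then
* apparent order in Qa when 30% of the Ky are converted (percent change of the rate of making Qo for one percent more Qa charged)

I start from that balance. Qa enters the round through its step with Ly, at a rate proportional to cQa, but it also leaves by the self-reaction to Vy, at a rate proportional to the square of cQa, much as an initiator is lost to its own recombination. So the two outflows match at 6.26 mM, and this crossover concentration, the cQa at which the whole catalyst charge sitting as Ly removes Qa as fast as the self-reaction does, is what I carry.

The charge of 47.5 mM stands above it, so Vy takes the early Qa faster than the round does. Dividing one outflow by the other and integrating down the whole charge gives a ceiling on Qa entering the round, 13.5 mM. That is less than the Ky charged, so in this flask Qa, though in excess, is the limiting reagent.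

The same balance in time puts cQa at 0.808 mM after 0.309 h, below the crossover. A catalyst then waits 0.427 min as Ly, but spends 0.0568 min per turn in Ty, Eb, Ul and Dx together. So I expect the resting state Ly with a share of 88.3%, which makes the rate close to first order in the cQa present; but that is not the charge, and part of any extra charge goes to Vy, so for the order in charged Qa I commit to a bound, below 1.00.

The forecast says Ly at 80%, a lower share than mine, and an order of 0.5, holding that “the slow Qa + Ly step limits the cycle”.

The flask gives Ly at 81.2% and an order of 0.57, so the forecast stands.

By 0.150 h this flask holds 4.30 mM of Qa, already under the crossover, and by 1.50 h Qo stops at 36.3% of the Ky charged, or 6.89 mM, below the ceiling, with 0% of the Qa left. The self-reaction is the largest single effect on the rate among the simulated runs : without it, the rate when 30% of the Ky are converted is 4.80 times the actual one. In that same run the apparent order in Qa drops from 0.57 to 0.14.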